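**Plan**

- Retrosynthetic cuts, in this order: the ring olefin C4=C5 (ring-closing metathesis); the C8 ester (side-chain acid); C11–C7 together with C11=C13 (lactone annulation with methylenation); C6–C7 (alkenylzinc plus acrolein); the 7,8- and 1,10-oxiranes; C1=C10 (Horner–Wadsworth–Emmons).
- Forward order: the open chain with the 1,10-epoxide and the C14 acetate first, then the C6 carbinol and the 7,8-epoxide, then the γ-lactone ring by closure of C11–C7, then the C8 ester, and the ten-membered ring last.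
- Enabling feature: in the lactone ring (O–C6–C7–C11–C12) the carbon C7 lies between two oxygen-bearing carbons, C6 (lactone O) and C8 (ester O). An O6-bound phosphonoacetate and a trans-7,8-oxirane therefore hold C11 in 5-exo reach of C7 with the C8 oxygen as leaving group. One SN2 closes the ring, sets C7 and frees the 8-hydroxyl; the phosphonate then delivers C13.
- Stereochemistry: C1/C10 and the side-chain oxirane from Sharpless epoxidations of Z-allylic alcohols; C6 from a ligand-controlled alkenylzinc addition; C7/C8 from a matched Sharpless epoxidation and the inversion at C7; 4Z from ring strain in the metathesis.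
- The 1,10-epoxide is made early and also keeps the 1(10)-olefin out of the metathesis.

Key step: step 10

Remark: atoms are numbered as in germacranolides (ring C1–C10, lactone C11–C13, C14 on C10, C15 on C4). Compounds 1, 3, 4, 10, 15 and 19 are assumed to be purchasable.

**Route**

Step 1
Reactants: 1 ethyl 4-methylpent-4-enoate
Product: 2 4-methylpent-4-enal
Conditions: iBu2AlH (1.05 equiv), CH2Cl2, −78 °C; aq. potassium sodium tartrate
Reagents that add atoms: none
Why: Low-temperature iBu2AlH reduction should stop at the tetrahedral O–Al(iBu)2 hemiacetal, which gives the aldehyde on work-up (partial ester reduction); no stereocentre is formed.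

Step 2
Reactants: 3 methyl 2-[bis(2,2,2-trifluoroethoxy)phosphoryl]acetate; 4 3-bromoprop-1-yne
Product: 5 methyl 2-[bis(2,2,2-trifluoroethoxy)phosphoryl]pent-4-ynoate
Conditions: NaH (1.0 equiv), THF, 0 °C to rt, 3 in slight excess
Reagents that add atoms: none
Why: SN2 C-alkylation of the sodium salt of 3 by the reactive propargylic bromide (phosphonate alkylation), the excess of 3 limiting double alkylation; the new centre is racemic and disappears in step 3.

Step 3
Reactants: 5 methyl 2-[bis(2,2,2-trifluoroethoxy)phosphoryl]pent-4-ynoate; 2 4-methylpent-4-enal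
Product: 6 methyl (2Z)-6-methyl-2-(prop-2-yn-1-yl)hepta-2,6-dienoate
Conditions: KN(SiMe3)2, 18-crown-6, THF, −78 °C
Reagents that add atoms: none
Why: Still–Gennari variant of the Horner–Wadsworth–Emmons reaction: fast elimination from the kinetically formed adduct should place the ester cis to the new chain (2Z), the geometry that later puts C14 cis to C2 and C9 trans to C2.

Step 4
Reactants: 6 methyl (2Z)-6-methyl-2-(prop-2-yn-1-yl)hepta-2,6-dienoate
Product: 7 (2Z)-6-methyl-2-(prop-2-yn-1-yl)hepta-2,6-dien-1-ol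
Conditions: iBu2AlH (2.2 equiv), CH2Cl2, −78 to 0 °C
Reagents that add atoms: none
Why: 1,2-reduction of the enoate to the allylic alcohol (iBu2AlH reduction) should leave the olefin geometry and the alkyne untouched.

Step 5
Reactants: 7 (2Z)-6-methyl-2-(prop-2-yn-1-yl)hepta-2,6-dien-1-ol
Product: 8 [(2S,3R)-3-(3-methylbut-3-en-1-yl)-2-(prop-2-yn-1-yl)oxiran-2-yl]methanol
Conditions: Ti(OiPr)4 (cat.), L-(+)-diethyl tartrate, tBuOOH, 4 Å MS, CH2Cl2, −20 °C
Reagents that add atoms: tert-butyl hydroperoxide CC(C)(C)OO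
Why: Sharpless asymmetric epoxidation: the Ti(OiPr)4–tartrate catalyst oxidises only the olefin of the allylic alcohol, and the face rule for L-(+)-tartrate should give the (2S,3R)-oxirane, which is C10 (S) and C1 (R) of the target.

Step 6
Reactants: 8 [(2S,3R)-3-(3-methylbut-3-en-1-yl)-2-(prop-2-yn-1-yl)oxiran-2-yl]methanol
Product: 9 [(2S,3R)-3-(3-methylbut-3-en-1-yl)-2-(prop-2-yn-1-yl)oxiran-2-yl]methyl acetate
Conditions: Ac2O, pyridine, DMAP (cat.), CH2Cl2, 0 °C
Reagents that add atoms: acetic anhydride CC(=O)OC(C)=O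
Why: Acylation of the primary alcohol (DMAP-catalysed acetylation) installs the C14 acetate of the target, which the later steps are chosen to tolerate.

Step 7
Reactants: 9 [(2S,3R)-3-(3-methylbut-3-en-1-yl)-2-(prop-2-yn-1-yl)oxiran-2-yl]methyl acetate; 10 prop-2-enal
Product: 13 {(2S,3R)-2-[(2E,4R)-4-hydroxyhexa-2,5-dien-1-yl]-3-(3-methylbut-3-en-1-yl)oxiran-2-yl}methyl acetate, via alkenyl(dicyclohexyl)borane 11 (not isolated), via alkenyl(methyl)zinc 12 (not isolated)
Conditions: Cy2BH (1.0 equiv), toluene, 0 °C to rt; Me2Zn, −78 °C; (−)-MIB (5 mol%), then 10, −20 °C; aq. NH4Cl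
Reagents that add atoms: none
Why: syn-Hydroboration of the terminal alkyne gives the (E)-alkenylborane, boron–zinc exchange gives 12, and the amino-alcohol-catalysed 1,2-addition to acrolein (catalytic asymmetric alkenylzinc addition) should deliver the alkenyl group to the Si face and set C6 as R, any 6S epimer being removed in step 8 where it is the slow-reacting partner.

Step 8
Reactants: 13 {(2S,3R)-2-[(2E,4R)-4-hydroxyhexa-2,5-dien-1-yl]-3-(3-methylbut-3-en-1-yl)oxiran-2-yl}methyl acetate
Product: 14 {(2S,3R)-2-({(2R,3R)-3-[(1R)-1-hydroxyprop-2-en-1-yl]oxiran-2-yl}methyl)-3-(3-methylbut-3-en-1-yl)oxiran-2-yl}methyl acetate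
Conditions: Ti(OiPr)4 (0.2 equiv), D-(−)-diisopropyl tartrate, tBuOOH, 4 Å MS, CH2Cl2, −20 °C
Reagents that add atoms: tert-butyl hydroperoxide CC(C)(C)OO
Why: Sharpless asymmetric epoxidation of a secondary (E)-allylic alcohol in the matched sense: with D-(−)-tartrate the (R)-carbinol should react fast at the C7=C8 olefin to give the erythro trans-epoxy alcohol, the vinyl group being both the mismatched and the less nucleophilic olefin, so reagent and C6 together set C7 and C8.

Step 9
Reactants: 14 {(2S,3R)-2-({(2R,3R)-3-[(1R)-1-hydroxyprop-2-en-1-yl]oxiran-2-yl}methyl)-3-(3-methylbut-3-en-1-yl)oxiran-2-yl}methyl acetate; 15 2-(diethoxyphosphoryl)acetic acid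
Product: 16 (1R)-1-[(2S,3R)-3-({(2S,3R)-2-[(acetyloxy)methyl]-3-(3-methylbut-3-en-1-yl)oxiran-2-yl}methyl)oxiran-2-yl]prop-2-en-1-yl 2-(diethoxyphosphoryl)acetate
Conditions: DCC, DMAP (cat.), CH2Cl2, 0 °C to rt
Reagents that add atoms: none
Why: Steglich esterification of the secondary alcohol under neutral conditions should leave both oxiranes intact and attaches C11/C12 to O6 without touching a stereocentre.

Step 10
Reactants: 16 (1R)-1-[(2S,3R)-3-({(2S,3R)-2-[(acetyloxy)methyl]-3-(3-methylbut-3-en-1-yl)oxiran-2-yl}methyl)oxiran-2-yl]prop-2-en-1-yl 2-(diethoxyphosphoryl)acetate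
Product: 18 {(2S,3R)-2-{(2R)-2-[(2R,3R)-2-ethenyl-4-methylidene-5-oxooxolan-3-yl]-2-hydroxyethyl}-3-(3-methylbut-3-en-1-yl)oxiran-2-yl}methyl acetate, via α-phosphono lactone 17 (not isolated)
Conditions: NaN(SiMe3)2 (1.05 equiv), THF, −40 to 45 °C; then (CH2O)n, 0 °C to rt
Reagents that add atoms: formaldehyde (as paraformaldehyde) C=O
Why: Proposed new method: NaN(SiMe3)2 forms the phosphonate-stabilised ester carbanion (C11), which the O6–C12 tether holds behind the C7–O bond of the trans-oxirane, so it should open the epoxide at C7 by intramolecular SN2 and close the γ-lactone; the C8 alkoxide is quenched at once by the acidic C11–H, and the resulting phosphonate anion of 17 is olefinated in the same flask by formaldehyde to give C11=C13. The closest known reaction types are the Stork epoxynitrile cyclisation, the base-mediated C2-selective opening of 2,3-epoxy alcohols by a carbamate nitrogen tethered through O1 (the same five-membered geometry), and the Horner–Wadsworth–Emmons methylenation of α-phosphono-γ-lactones made by intermolecular epoxide opening. The one ring closed is the five-membered lactone, in the 5-exo-tet mode with respect to the breaking C7–O bond. C7 is set by inversion at the oxirane carbon, which turns the erythro trans-epoxy ester into the 6,7-trans lactone (7R); C8 keeps the oxirane configuration and appears as the free (8R)-hydroxyl; C6 is not touched. The step needs attack at C7 and not at C8 (6-endo, δ-lactone), and it must not run on to Wadsworth–Emmons cyclopropanation or lactone migration to O8; the short ester tether and the exo preference of epoxide openings favour C7, the fast proton transfer from C11–H removes the alkoxide that would cause the other two, and the temperature stays at or below 45 °C before formaldehyde is added.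

Step 11
Reactants: 19 methyl (2Z)-2-methylbut-2-enoate
Product: 20 (2Z)-2-methylbut-2-en-1-ol
Conditions: iBu2AlH (2.2 equiv), Et2O, −78 to 0 °C
Reagents that add atoms: none
Why: 1,2-reduction of the angelate ester (iBu2AlH reduction) should give the Z-allylic alcohol without isomerisation to the tiglyl series.

Step 12
Reactants: 20 (2Z)-2-methylbut-2-en-1-ol
Product: 21 [(2R,3S)-2,3-dimethyloxiran-2-yl]methanol
Conditions: Ti(OiPr)4 (cat.), D-(−)-diethyl tartrate, tBuOOH, 4 Å MS, CH2Cl2, −20 °C
Reagents that add atoms: tert-butyl hydroperoxide CC(C)(C)OO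
Why: Sharpless asymmetric epoxidation; the face rule for D-(−)-tartrate should give the (2R,3S)-epoxy alcohol, whose oxidation gives the (2S,3S)-acid of the side chain with the methyl groups trans as in the target.

Step 13
Reactants: 21 [(2R,3S)-2,3-dimethyloxiran-2-yl]methanol
Product: 22 (2S,3S)-2,3-dimethyloxirane-2-carboxylic acid
Conditions: TEMPO (cat.), PhI(OAc)2 (2.2 equiv), MeCN–H2O, rt
Reagents that add atoms: water O
Why: Oxoammonium-mediated oxidation of the primary alcohol through the aldehyde hydrate to the acid (TEMPO/PhI(OAc)2 oxidation) is mild enough for the oxirane and does not touch either stereocentre.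

Step 14
Reactants: 18 {(2S,3R)-2-{(2R)-2-[(2R,3R)-2-ethenyl-4-methylidene-5-oxooxolan-3-yl]-2-hydroxyethyl}-3-(3-methylbut-3-en-1-yl)oxiran-2-yl}methyl acetate; 22 (2S,3S)-2,3-dimethyloxirane-2-carboxylic acid
Product: 23 (1R)-2-{(2S,3R)-2-[(acetyloxy)methyl]-3-(3-methylbut-3-en-1-yl)oxiran-2-yl}-1-[(2R,3R)-2-ethenyl-4-methylidene-5-oxooxolan-3-yl]ethyl (2S,3S)-2,3-dimethyloxirane-2-carboxylate
Conditions: 2-methyl-6-nitrobenzoic anhydride, Et3N, DMAP, CH2Cl2, rt
Reagents that add atoms: none
Why: Shiina esterification (mixed aromatic anhydride, DMAP acyl transfer) is suited to an α-quaternary acid and a hindered secondary alcohol and should acylate O8 with retention at C8.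

Step 15
Reactants: 23 (1R)-2-{(2S,3R)-2-[(acetyloxy)methyl]-3-(3-methylbut-3-en-1-yl)oxiran-2-yl}-1-[(2R,3R)-2-ethenyl-4-methylidene-5-oxooxolan-3-yl]ethyl (2S,3S)-2,3-dimethyloxirane-2-carboxylate
Product: 24 (1R,4Z,6R,7R,8R,10S)-14-acetoxy-1,10-epoxy-8-{[(2S,3S)-2,3-dimethyloxirane-2-carbonyl]oxy}germacra-4,11(13)-dien-12,6-olide (CNP0232260.1)
Conditions: second-generation Hoveyda–Grubbs catalyst (15 mol%), 1,4-benzoquinone (cat.), toluene (1 mM), 80 °C
Reagents that add atoms: none
Why: Ring-closing metathesis between the C5 vinyl group and the C4 isopropenyl group, the only olefin pair that can close a ring (the 1(10)-olefin is present as its oxirane and the α-methylene lactone is inert), should give the ten-membered ring, whose strain enforces the 4Z geometry.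

**Compound list**

1 | ethyl 4-methylpent-4-enoate | CCOC(=O)CCC(C)=C | starting material
2 | 4-methylpent-4-enal | O=CCCC(C)=C | intermediate
3 | methyl 2-[bis(2,2,2-trifluoroethoxy)phosphoryl]acetate | COC(=O)CP(=O)(OCC(F)(F)F)OCC(F)(F)F | starting material
4 | 3-bromoprop-1-yne | C#CCBr | starting material
5 | methyl 2-[bis(2,2,2-trifluoroethoxy)phosphoryl]pent-4-ynoate (racemic) | COC(=O)C(CC#C)P(=O)(OCC(F)(F)F)OCC(F)(F)F | intermediate
6 | methyl (2Z)-6-methyl-2-(prop-2-yn-1-yl)hepta-2,6-dienoate | C#CC/C(C(=O)OC)=C/CCC(C)=C | intermediate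
7 | (2Z)-6-methyl-2-(prop-2-yn-1-yl)hepta-2,6-dien-1-ol | C#CC/C(CO)=C/CCC(C)=C | intermediate
8 | [(2S,3R)-3-(3-methylbut-3-en-1-yl)-2-(prop-2-yn-1-yl)oxiran-2-yl]methanol | C#CC[C@@]1(CO)O[C@@H]1CCC(C)=C | intermediate
9 | [(2S,3R)-3-(3-methylbut-3-en-1-yl)-2-(prop-2-yn-1-yl)oxiran-2-yl]methyl acetate | C#CC[C@@]1(COC(C)=O)O[C@@H]1CCC(C)=C | intermediate
10 | prop-2-enal (acrolein) | C=CC=O | starting material
11 | {(2S,3R)-2-[(2E)-3-(dicyclohexylboranyl)prop-2-en-1-yl]-3-(3-methylbut-3-en-1-yl)oxiran-2-yl}methyl acetate | C1CCCCC1B(C1CCCCC1)/C=C/C[C@@]1(COC(C)=O)O[C@@H]1CCC(C)=C | intermediate (not isolated)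
12 | {(2S,3R)-2-[(2E)-3-(methylzincio)prop-2-en-1-yl]-3-(3-methylbut-3-en-1-yl)oxiran-2-yl}methyl acetate | C[Zn]/C=C/C[C@@]1(COC(C)=O)O[C@@H]1CCC(C)=C | intermediate (not isolated)
13 | {(2S,3R)-2-[(2E,4R)-4-hydroxyhexa-2,5-dien-1-yl]-3-(3-methylbut-3-en-1-yl)oxiran-2-yl}methyl acetate | O[C@H](C=C)/C=C/C[C@@]1(COC(C)=O)O[C@@H]1CCC(C)=C | intermediate
14 | {(2S,3R)-2-({(2R,3R)-3-[(1R)-1-hydroxyprop-2-en-1-yl]oxiran-2-yl}methyl)-3-(3-methylbut-3-en-1-yl)oxiran-2-yl}methyl acetate | O[C@H](C=C)[C@H]1O[C@@H]1C[C@@]2(COC(C)=O)O[C@@H]2CCC(C)=C | intermediate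
15 | 2-(diethoxyphosphoryl)acetic acid | CCOP(=O)(OCC)CC(=O)O | starting material
16 | (1R)-1-[(2S,3R)-3-({(2S,3R)-2-[(acetyloxy)methyl]-3-(3-methylbut-3-en-1-yl)oxiran-2-yl}methyl)oxiran-2-yl]prop-2-en-1-yl 2-(diethoxyphosphoryl)acetate | CCOP(=O)(OCC)CC(=O)O[C@H](C=C)[C@H]1O[C@@H]1C[C@@]2(COC(C)=O)O[C@@H]2CCC(C)=C | intermediate
17 | diethyl [(4R,5R)-4-{(1R)-2-[(2S,3R)-2-[(acetyloxy)methyl]-3-(3-methylbut-3-en-1-yl)oxiran-2-yl]-1-hydroxyethyl}-5-ethenyl-2-oxooxolan-3-yl]phosphonate (both C3 epimers; present as its sodium salt) | CCOP(=O)(OCC)C1C(=O)O[C@H](C=C)[C@H]1[C@H](O)C[C@@]2(COC(C)=O)O[C@@H]2CCC(C)=C | intermediate (not isolated)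
18 | {(2S,3R)-2-{(2R)-2-[(2R,3R)-2-ethenyl-4-methylidene-5-oxooxolan-3-yl]-2-hydroxyethyl}-3-(3-methylbut-3-en-1-yl)oxiran-2-yl}methyl acetate | C=C1C(=O)O[C@H](C=C)[C@H]1[C@H](O)C[C@@]2(COC(C)=O)O[C@@H]2CCC(C)=C | intermediate
19 | methyl (2Z)-2-methylbut-2-enoate (methyl angelate) | C/C=C(/C)C(=O)OC | starting material
20 | (2Z)-2-methylbut-2-en-1-ol | C/C=C(/C)CO | intermediate
21 | [(2R,3S)-2,3-dimethyloxiran-2-yl]methanol | OC[C@@]1(C)O[C@H]1C | intermediate
22 | (2S,3S)-2,3-dimethyloxirane-2-carboxylic acid | OC(=O)[C@@]1(C)O[C@H]1C | intermediate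
23 | (1R)-2-{(2S,3R)-2-[(acetyloxy)methyl]-3-(3-methylbut-3-en-1-yl)oxiran-2-yl}-1-[(2R,3R)-2-ethenyl-4-methylidene-5-oxooxolan-3-yl]ethyl (2S,3S)-2,3-dimethyloxirane-2-carboxylate | C=C1C(=O)O[C@H](C=C)[C@H]1[C@H](OC(=O)[C@@]2(C)O[C@H]2C)C[C@@]2(COC(C)=O)O[C@@H]2CCC(C)=C | intermediate
24 | (1R,4Z,6R,7R,8R,10S)-14-acetoxy-1,10-epoxy-8-{[(2S,3S)-2,3-dimethyloxirane-2-carbonyl]oxy}germacra-4,11(13)-dien-12,6-olide | C=C1C(=O)O[C@@H]2/C=C(/C)CC[C@H]3O[C@]3(COC(C)=O)C[C@@H](OC(=O)[C@@]3(C)O[C@H]3C)[C@@H]12 | target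

**Step count**

Total: 15 steps. Longest linear sequence: 11 steps (steps 1, 3, 4, 5, 6, 7, 8, 9, 10, 14, 15).

**Steps most likely to fail**

1. Step 10 (Proposed new method). What may go wrong: the carbanion may attack C8 instead of C7, or cyclise so slowly that phosphoryl migration and cyclopropane formation take over on warming.
Fallback (known chemistry, radical instead of anionic closure of C11–C7): it sets out from 7 and comes back at 23. Cp2TiCl would also open the trisubstituted 1,10-oxirane, so that epoxide is made only after the radical step. Silylation of 7 (TBSCl, imidazole) would give silyl ether F1. The alkenylzinc addition of step 7 would give dienol F2, and the epoxidation of step 8 epoxy alcohol F3. O-Alkylation with 4 (NaH, Bu4NI, THF, 0 °C) would give propargyl ether F4. Cp2TiCl (trivalent titanium, from Cp2TiCl2 and Zn dust, THF, rt) would open the 7,8-oxirane homolytically to the C7 radical; this radical closes 5-exo-dig onto the alkyne, trans to the vinyl group, to give 3-methylenetetrahydrofuran F5 with the 8-hydroxyl free. Esterification with 22 as in step 14 would give ester F6. Allylic oxidation of the ring CH2 next to oxygen (CrO3·3,5-dimethylpyrazole, CH2Cl2, −20 °C) would give α-methylene lactone F7. HF·pyridine would give alcohol F8, epoxidation as in step 5 epoxy alcohol F9, and acetylation as in step 6 leads to 23.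

2. Step 15. What may go wrong: slow initiation at two hindered olefins and the strain of a ten-membered ring already carrying the trans-fused lactone may lead to oligomerisation.
Fallback (ring first, lactone second): it sets out from 14 and comes back at 24. Metathesis of 14 (same catalyst, toluene, 1 mM, 80 °C), helped by the free allylic hydroxyl and not yet constrained by the lactone, would give ten-membered bis-epoxy alcohol F10. Esterification with 15 as in step 9 would give phosphonoacetate F11. The conditions of step 10 would give, through α-phosphono lactone F12, hydroxy lactone F13, and esterification with 22 as in step 14 gives 24.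

3. Step 7. What may go wrong: poor facial selectivity in the addition to acrolein, or attack of the boron and zinc reagents on the epoxy acetate.
Fallback (racemic coupling plus kinetic resolution): it sets out from 9 and comes back at 14. Hydrozirconation (Cp2Zr(H)Cl, THF, rt) would give alkenylzirconocene F14, and iodinolysis (I2, 0 °C) vinyl iodide F15. Nozaki–Hiyama–Kishi coupling with 10 (CrCl2, NiCl2 cat., DMF, rt) would give epimer mixture F16. The epoxidation of step 8 then acts as a Sharpless kinetic resolution that converts only the 6R epimer into 14.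

**Further compounds**

F1 | step 10 | tert-butyl(dimethyl){[(2Z)-6-methyl-2-(prop-2-yn-1-yl)hepta-2,6-dien-1-yl]oxy}silane | C#CC/C(CO[Si](C)(C)C(C)(C)C)=C/CCC(C)=C
F2 | step 10 | (3R,4E,7Z)-7-({[tert-butyl(dimethyl)silyl]oxy}methyl)-11-methyldodeca-1,4,7,11-tetraen-3-ol | O[C@H](C=C)/C=C/C/C(CO[Si](C)(C)C(C)(C)C)=C/CCC(C)=C
F3 | step 10 | (1R)-1-{(2R,3R)-3-[(2Z)-2-({[tert-butyl(dimethyl)silyl]oxy}methyl)-6-methylhepta-2,6-dien-1-yl]oxiran-2-yl}prop-2-en-1-ol | O[C@H](C=C)[C@H]1O[C@@H]1C/C(CO[Si](C)(C)C(C)(C)C)=C/CCC(C)=C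
F4 | step 10 | prop-2-yn-1-yl ether of F3 at the secondary hydroxyl | C#CCO[C@H](C=C)[C@H]1O[C@@H]1C/C(CO[Si](C)(C)C(C)(C)C)=C/CCC(C)=C
F5 | step 10 | 3-methylidenetetrahydrofuran analogue of 18 (ring CH2 in place of the lactone C=O, C1=C10 olefin and C14 silyl ether in place of oxirane and acetate) | C=C1CO[C@H](C=C)[C@H]1[C@H](O)C/C(CO[Si](C)(C)C(C)(C)C)=C/CCC(C)=C
F6 | step 10 | (2S,3S)-2,3-dimethyloxirane-2-carboxylate of F5 | C=C1CO[C@H](C=C)[C@H]1[C@H](OC(=O)[C@@]2(C)O[C@H]2C)C/C(CO[Si](C)(C)C(C)(C)C)=C/CCC(C)=C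
F7 | step 10 | α-methylene lactone from F6 (C14 silyl ether, C1=C10 olefin) | C=C1C(=O)O[C@H](C=C)[C@H]1[C@H](OC(=O)[C@@]2(C)O[C@H]2C)C/C(CO[Si](C)(C)C(C)(C)C)=C/CCC(C)=C
F8 | step 10 | C14 alcohol from F7 | C=C1C(=O)O[C@H](C=C)[C@H]1[C@H](OC(=O)[C@@]2(C)O[C@H]2C)C/C(CO)=C/CCC(C)=C
F9 | step 10 | 1,10-epoxy alcohol from F8 (23 lacking the acetyl group) | C=C1C(=O)O[C@H](C=C)[C@H]1[C@H](OC(=O)[C@@]2(C)O[C@H]2C)C[C@@]2(CO)O[C@@H]2CCC(C)=C
F10 | step 15 | ten-membered bis-epoxy allylic alcohol (ring-closed 14, 4Z) | O[C@@H]1/C=C(/C)CC[C@H]2O[C@]2(COC(C)=O)C[C@H]3O[C@H]13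
F11 | step 15 | 2-(diethoxyphosphoryl)acetate of F10 | CCOP(=O)(OCC)CC(=O)O[C@@H]1/C=C(/C)CC[C@H]2O[C@]2(COC(C)=O)C[C@H]3O[C@H]13
F12 | step 15 | ten-membered α-phosphono lactone (not isolated) | CCOP(=O)(OCC)C1C(=O)O[C@@H]2/C=C(/C)CC[C@H]3O[C@]3(COC(C)=O)C[C@@H](O)[C@@H]12
F13 | step 15 | 8-hydroxy lactone (24 lacking the side-chain ester) | C=C1C(=O)O[C@@H]2/C=C(/C)CC[C@H]3O[C@]3(COC(C)=O)C[C@@H](O)[C@@H]12
F14 | step 7 | (E)-alkenyl(chloro)bis(cyclopentadienyl)zirconium from 9 (not isolated) | Cl[Zr](C1C=CC=C1)(C1C=CC=C1)/C=C/C[C@@]1(COC(C)=O)O[C@@H]1CCC(C)=C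
F15 | step 7 | {(2S,3R)-2-[(2E)-3-iodoprop-2-en-1-yl]-3-(3-methylbut-3-en-1-yl)oxiran-2-yl}methyl acetate | I/C=C/C[C@@]1(COC(C)=O)O[C@@H]1CCC(C)=C
F16 | step 7 | mixture of 13 and its C6 epimer | OC(C=C)/C=C/C[C@@]1(COC(C)=O)O[C@@H]1CCC(C)=C
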